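(The numbers in the tables are simulated with constants of no real substance.)

Which flask ends with more target?

| flask | substrate | partner | free catalyst | remark | time |
|---|---|---|---|---|---|
| dawn | 0.16 M | 0.128 M | 4 mM | run made earlier |  |
| winter | 0.080 M | 0.128 M | 4 mM | run made earlier |  |
| midnight | 0.32 M | 0.128 M | 4 mM | run made earlier |  |
| alpha | 0.16 M | 0.128 M | 4.0 mM | everything together at the start | 15 h |
| epsilon | 0.16 M | 0.128 M (fed, over 6.0 h) | 4.0 mM | all else is in the flask from the start; the feed brings no volume worth counting | 15 h |
| zeta | 0.16 M (fed, over 6.0 h) | 0.128 M | 4.0 mM | all else is in the flask from the start; the feed brings no volume worth counting | 15 h |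

| run | time / h | target / % |
|---|---|---|
| dawn | 2.00 | 22.2 |
| dawn | 4.00 | 36.1 |
| dawn | 6.00 | 45.1 |
| dawn | 8.00 | 50.7 |
| dawn | 10.0 | 49.8 |
| dawn | 12.0 | 50.3 |
| dawn | 15.0 | 49.4 |
| winter | 0.667 | 18.4 |
| winter | 1.00 | 25.9 |
| winter | 1.50 | 37.4 |
| winter | 2.50 | 60.7 |
| winter | 4.00 | 79.8 |
| winter | 6.00 | 80.2 |
| winter | 10.0 | 80.0 |
| midnight | 1.33 | 6.0 |
| midnight | 2.50 | 8.2 |
| midnight | 4.00 | 9.9 |
| midnight | 5.00 | 10.4 |
| midnight | 6.00 | 9.9 |
| midnight | 8.00 | 8.2 |
| midnight | 10.0 | 5.7 |

(scatter of a reading: 0.5 percentage points)

* the flask with the highest amount of target, in percent of the substrate charged ("all alike" if they lie within 1.5 percentage points) (alpha / epsilon / zeta / all alike)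
* final target, as a percentage of the substrate charged, in alpha
* final target, as a percentage of the substrate charged, in epsilon
* final target, as a percentage of the substrate charged, in zeta

- the analysis behind the earlier runs scatters by 0.5 percentage points, standard deviation

Midnight's target falls from 10.4 % at 5.00 h to 5.7 % at 10.0 h, so I suppose that substrate eats target, one of each, and that every target formed costs one partner. Target made equals partner turned over, target kept is made minus eaten, and substrate consumed is made plus eaten. With partner charged below substrate, the substrate gone and every partner turned into target, a flask ends at two [partner] − [substrate], as charged: 0.0960 M, my ceiling (the stoichiometric limit), or 60.0 % of the substrate charged. Each partner that stays idle takes two targets off this ceiling, and each substrate left over adds one. Dawn's reading of 50.3 % at 12.0 h, its substrate taken as gone, then reads as about 7.76 mM of idle partner. So I commit to alpha at dawn's plateau, and to both fed flasks below the ceiling if their substrate is consumed.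

The forecast names zeta, with 50 % for alpha, 56 % for epsilon and 61 % for zeta. Of epsilon it says “The ceiling is about 0.096 M”. Its zeta stands higher than my ceiling, and there we differ.

The flasks give 50.6 %, 48.0 % and 59.0 % in that order. So zeta leads, and epsilon lies 8 percentage points under the forecast.

    catalyst intermediate A ⇌ by-product + catalyst intermediate B (K = 0.470 M, k = 26.8 h⁻¹)
    substrate + catalyst intermediate C → catalyst intermediate D (k = 1610 M⁻¹ h⁻¹)
    partner + free catalyst → catalyst intermediate A (k = 217 M⁻¹ h⁻¹)
    catalyst intermediate B → catalyst intermediate C (k = 22.6 h⁻¹)
    substrate + target → side product (k = 2.65 M⁻¹ h⁻¹)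
    catalyst intermediate D → free catalyst + target (k = 31.4 h⁻¹)

Epsilon ends with 0 % of its substrate, so its distance below the ceiling puts idle partner at 9.58 mM. The flask shows 4.4 % of the partner charge unused and 99.9 % of the catalyst held as catalyst intermediates A, B and C, together 9.58 mM. The neighbour, epsilon with 0.077 M of partner, has a ceiling of −0.00600 M, below zero, so some substrate must stay. It keeps 17.2 % of the charge, with 0.0218 % of its partner unused. Ceiling plus that substrate gives 13.4 %, and the flask holds 13.4 %.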